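- Two questions stood before me, how much D and G together the flask held at its end and how near J came to saturation, and what I had to answer them was the eta run.

all flasks: L 31 mM (held)
- eta: E 0.11 M; run made earlier
- flask: E 0.076 M; time 50 min

eta run (percent of the E charged)

| time / min | D / % | G / % | E / % |
|---|---|---|---|
| 1.33 | 1.8 | 0.2 | 99.2 |
| 2.00 | 2.0 | 0 | 99.0 |
| 3.00 | 2.3 | 0 | 97.7 |
| 4.00 | 3.9 | 0 | 95.1 |
| 6.00 | 7.0 | 0 | 92.9 |
| 10.0 | 11.7 | 0.4 | 88.6 |
| 15.0 | 17.8 | 0.8 | 81.7 |

(scatter of a reading: 0.5 percentage points)

* amount of D and G together at 50 min, in percent of the E charged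
* concentration of J in solution at 50 min, in percent of saturation

- what is said of D includes G
- G is a solid; its amount is given per volume of the solution
- the analysis behind the earlier runs scatters by 0.5 percentage points, standard deviation
- at the start none of L is in solution
- J is what L becomes in solution

- I worked from the slope of D in the eta run, 1.31 mM min⁻¹, and called it the feed: the rate at which dissolving L supplies J, taken as the rate-limiting step.
- The slope read 1.28 mM min⁻¹ up to 6.00 min and 1.32 mM min⁻¹ after it, while E fell to 81.7%; with this scatter, one run merely leans towards a rate that ignores cE, but I committed to it.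
- The first rung of my ladder was the use of J: D read 1.8% at 1.33 min, close to the line of the feed, though the readings at 3.00 min and 4.00 min lay under it, so I took 1.33 min as a rough upper mark for how long J lasted at the eta charge.
- The next rung was the filling time, cL/feed, 23.7 min, which lay 1.25 powers of ten higher, so I expected cJ to stay low in the eta run.
- The top rung was the charge time, cE/feed, 58.2 min, just above the asked 50 min, so I reckoned y as 85.9% for the flask.
- That reckoning left 10.7 mM of E; taking the use of J as proportional to cE stretched it to 13.6 min, so I put cJ at about 36.5% of saturation or lower.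
- The forecast gave 55% and 80%, saying “I lean towards the chemical case”.

- The flask gave 77.2% and 13.0%.

    G ⇌ D, rate k1*(cs1 - [D]) while solid is left; crystals form when [D] > cs1 (solubility = 32.0 mM, k = 0.00339 s⁻¹)
    J ⇌ X (K = 7.80, k = 1.25 × 10⁻⁴ s⁻¹)
    E + J → D (k = 0.248 L mol⁻¹ s⁻¹)
    L ⇌ J, rate k4*(csat - [J]) (kL = 7.54 × 10⁻⁴ s⁻¹)
    J + D → Z (k = 0.00536 L mol⁻¹ s⁻¹)

- The most that L could deliver by 50 min into a solution kept empty was 92.3% of the E charged. Over those 50 min the flask made D and G at a mean 1.17 mM min⁻¹, less than the feed of 1.31 mM min⁻¹. For a second flask, the same but charged with 0.19 M of E, the feed reckons to 34.5%, and that flask held 35.4% of D and G.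

The runs are calculated with constants of no real substance; scatter was added.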